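**Retrosynthetic overview**

- The route rests on the 2,6-cis tetrahydropyran-4-one ring (O1, C2 with the guaiacyl group, C3, C4 ketone, C5, C6 with the C7–C8 side chain). C4 is carried as an exocyclic methylene, so that O1–C6 and C5–C6 can be made together in one oxocarbenium–allylsilane annulation.
- End game: C4=O from C4=CH2 by oxidative cleavage; the three hydroxyls from one aryl pivalate and two benzyl ethers.
- Ring disconnection (the only ring, closed in step 8): methylenepyran 16 from aryl hydroxy allylsilane 6 (aryl, C2–C5) and α-benzyloxy aldehyde 14 (C6–C8, second aryl).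
- 6 comes from pivaloyl vanillin 2 and the bifunctional allylstannane 4 by catalytic asymmetric allylation; 14 comes from O-benzyl-L-tyrosine.
- Stereochemistry: C7 from the chiral pool, C2 by catalyst control, C6 relayed from C2 in the chair closure.

Key step: step 8

Assumption: the (S)-BINOL/Ti(OiPr)4 catalyst is taken to direct the stannane to the Si face of aryl aldehyde 2, as with allyltributylstannane; the mirror-image ligand would be used if the sense proved opposite.

**Route**

Step 1
Reactants: 1 vanillin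
Product: 2 4-formyl-2-methoxyphenyl pivalate
Conditions: PivCl, Et3N, DMAP (cat.), CH2Cl2, 0 °C → rt
Reagents that add atoms: pivaloyl chloride CC(C)(C)C(=O)Cl
Why: DMAP-catalysed O-acylation of the phenol gives the aryl pivalate, which masks the phenol and lowers the donor power of the para oxygen for the later cationic step, while the aldehyde is untouched.

Step 2
Reactants: 3 2-(chloromethyl)allyltrimethylsilane
Product: 4 tributyl{2-[(trimethylsilyl)methyl]prop-2-en-1-yl}stannane
Conditions: Bu3SnH, LiN(iPr)2, THF, 0 °C; then 3, −78 °C → rt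
Reagents that add atoms: tributyltin hydride CCCC[SnH](CCCC)CCCC (lithiated in the flask to Bu3SnLi, [Li][Sn](CCCC)(CCCC)CCCC)
Why: Nucleophilic substitution of the allylic chloride by Bu3SnLi (SN2 and SN2' give the same compound) is the standard allylstannane synthesis and leaves the allylsilane intact.

Step 3
Reactants: 2 4-formyl-2-methoxyphenyl pivalate, 4 tributyl{2-[(trimethylsilyl)methyl]prop-2-en-1-yl}stannane
Product: 6 4-[(1S)-1-hydroxy-3-[(trimethylsilyl)methyl]but-3-en-1-yl]-2-methoxyphenyl pivalate, via tributylstannyl ether 5 (not isolated)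
Conditions: (S)-BINOL (20 mol %), Ti(OiPr)4 (10 mol %), 4 Å MS, CH2Cl2, −20 °C; aq. NaHCO3 work-up
Reagents that add atoms: none
Why: Keck asymmetric allylation, in which the BINOL–titanium Lewis acid activates the aldehyde and only the more nucleophilic allylstannane terminus adds (the allylsilane survives), the (S)-ligand directing attack to the Si face to set C2 as S; the tin alkoxide is hydrolysed on work-up.

Step 4
Reactants: 7 O-benzyl-L-tyrosine
Product: 10 (S)-3-[4-(benzyloxy)phenyl]-2-hydroxypropanoic acid, via diazonium carboxylate 8 (not isolated), via α-lactone 9 (not isolated)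
Conditions: NaNO2, 1 M H2SO4, 1,4-dioxane/H2O, 0 °C → rt
Reagents that add atoms: water O
Why: Diazotisation of the α-amino acid goes with net retention, because the carboxylate displaces N2 with inversion to the α-lactone and water opens it with a second inversion; the aryl benzyl ether protects the ring from nitrosation.

Step 5
Reactants: 10 (S)-3-[4-(benzyloxy)phenyl]-2-hydroxypropanoic acid
Product: 11 methyl (S)-3-[4-(benzyloxy)phenyl]-2-hydroxypropanoate
Conditions: MeOH, H2SO4 (cat.), reflux
Reagents that add atoms: methanol CO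
Why: Fischer esterification under catalytic acid does not touch the secondary alcohol, the aryl benzyl ether or the stereocenter.

Step 6
Reactants: 11 methyl (S)-3-[4-(benzyloxy)phenyl]-2-hydroxypropanoate
Product: 12 methyl (S)-2-(benzyloxy)-3-[4-(benzyloxy)phenyl]propanoate
Conditions: BnOC(=NH)CCl3, TfOH (cat.), cyclohexane/CH2Cl2, 0 °C → rt
Reagents that add atoms: benzyl 2,2,2-trichloroacetimidate N=C(OCc1ccccc1)C(Cl)(Cl)Cl
Why: Acid-catalysed O-benzylation with the trichloroacetimidate needs no base, so the α-stereocenter of the hydroxy ester should not epimerise.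

Step 7
Reactants: 12 methyl (S)-2-(benzyloxy)-3-[4-(benzyloxy)phenyl]propanoate
Product: 14 (S)-2-(benzyloxy)-3-[4-(benzyloxy)phenyl]propanal, via aluminium hemiacetal 13 (not isolated)
Conditions: iBu2AlH (1.1 equiv), CH2Cl2, −78 °C; MeOH, then aq. potassium sodium tartrate
Reagents that add atoms: none
Why: Partial reduction of the α-alkoxy ester with iBu2AlH stops at the chelated aluminium hemiacetal, which releases the aldehyde only on work-up; the crude aldehyde is used at once so that C7 does not epimerise.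

Step 8
Reactants: 6 4-[(1S)-1-hydroxy-3-[(trimethylsilyl)methyl]but-3-en-1-yl]-2-methoxyphenyl pivalate, 14 (S)-2-(benzyloxy)-3-[4-(benzyloxy)phenyl]propanal
Product: 16 4-[(2S,6R)-6-{(1S)-1-(benzyloxy)-2-[4-(benzyloxy)phenyl]ethyl}-4-methylenetetrahydro-2H-pyran-2-yl]-2-methoxyphenyl pivalate, via oxocarbenium triflate 15 (not isolated)
Conditions: Me3SiOTf (1.1 equiv), Et2O, −78 °C; iPr2NEt, then aq. NaHCO3
Reagents that add atoms: none
Why: Me3SiOTf condenses the C2 hydroxyl of 6 with the aldehyde carbon of 14 to the (E)-oxocarbenium ion 15 (O1–C6 bond), and the terminal alkene carbon of the allylsilane (the future C5) then attacks C6 in a 6-endo-trig closure through a chair, forming C5–C6 and the tetrahydropyran ring. The positive charge developing at C4 is stabilised by the β-silicon and is discharged by loss of the Me3Si group, which leaves C4 as the exocyclic methylene and regenerates the silyl triflate. The reaction type is the pyran annulation of β-hydroxy allylsilanes with aldehydes (intramolecular Sakurai or silyl-Prins cyclisation). The new stereocenter C6 is controlled by C2: in the chair the C2 aryl group and the C6 side chain both lie equatorial on the (E)-oxocarbenium ion, so the 2,6-cis ring (2S,6R) should form whichever configuration C7 has. The step needs ring closure to outrun ionisation of the benzylic C2–O1 bond (2-oxonia-Cope scrambling of C2) and enolisation of the α-alkoxy aldehyde; the highly nucleophilic allylsilane makes closure fast at −78 °C, the pivalate removes the para oxygen as a donor, and the benzyl ether at C7 keeps 14 slow to enolise.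

Step 9
Reactants: 16 4-[(2S,6R)-6-{(1S)-1-(benzyloxy)-2-[4-(benzyloxy)phenyl]ethyl}-4-methylenetetrahydro-2H-pyran-2-yl]-2-methoxyphenyl pivalate
Product: 18 4-[(2S,6R)-6-{(1S)-1-(benzyloxy)-2-[4-(benzyloxy)phenyl]ethyl}-4-oxotetrahydro-2H-pyran-2-yl]-2-methoxyphenyl pivalate, via diol 17 (not isolated)
Conditions: OsO4 (cat.), NaIO4, 2,6-lutidine, 1,4-dioxane/H2O, rt
Reagents that add atoms: osmium tetroxide O=[Os](=O)(=O)=O (source of the ketone oxygen; kept in turnover by sodium periodate [Na+].[O-]I(=O)(=O)=O)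
Why: Lemieux–Johnson oxidation (dihydroxylation of the 1,1-disubstituted alkene, then periodate cleavage of the diol) unmasks the C4 ketone, with 2,6-lutidine as buffer, while the pivalate keeps the guaiacyl phenol safe from periodate.

Step 10
Reactants: 18 4-[(2S,6R)-6-{(1S)-1-(benzyloxy)-2-[4-(benzyloxy)phenyl]ethyl}-4-oxotetrahydro-2H-pyran-2-yl]-2-methoxyphenyl pivalate
Product: 19 (2S,6R)-2-(4-hydroxy-3-methoxyphenyl)-6-{(1S)-1-(benzyloxy)-2-[4-(benzyloxy)phenyl]ethyl}tetrahydro-4H-pyran-4-one
Conditions: K2CO3, MeOH, 0 °C → rt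
Reagents that add atoms: none
Why: Base-promoted transesterification cleaves the activated aryl ester and frees the phenol; a reversible retro-oxa-Michael opening, should it occur, recloses to the diequatorial 2,6-cis ring, and C7 is not acidic.

Step 11
Reactants: 19 (2S,6R)-2-(4-hydroxy-3-methoxyphenyl)-6-{(1S)-1-(benzyloxy)-2-[4-(benzyloxy)phenyl]ethyl}tetrahydro-4H-pyran-4-one
Product: 20 (2S,6R)-2-(4-hydroxy-3-methoxyphenyl)-6-[(1S)-1-hydroxy-2-(4-hydroxyphenyl)ethyl]tetrahydro-4H-pyran-4-one
Conditions: H2 (1 atm), 10% Pd/C, EtOAc, rt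
Reagents that add atoms: none
Why: Catalytic hydrogenolysis removes the aryl and the alkyl benzyl ether, and under neutral conditions the hindered secondary benzylic ring ether C2–O1 and the ketone should be retained.

**Compound list**

1 | vanillin | COc1cc(C=O)ccc1O | starting material
2 | 4-formyl-2-methoxyphenyl pivalate | COc1cc(C=O)ccc1OC(=O)C(C)(C)C | intermediate
3 | 2-(chloromethyl)allyltrimethylsilane | C=C(CCl)C[Si](C)(C)C | starting material
4 | tributyl{2-[(trimethylsilyl)methyl]prop-2-en-1-yl}stannane | C=C(C[Si](C)(C)C)C[Sn](CCCC)(CCCC)CCCC | intermediate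
5 | tributylstannyl ether of 6 (not isolated) | COc1cc([C@@H](O[Sn](CCCC)(CCCC)CCCC)CC(=C)C[Si](C)(C)C)ccc1OC(=O)C(C)(C)C | intermediate
6 | 4-[(1S)-1-hydroxy-3-[(trimethylsilyl)methyl]but-3-en-1-yl]-2-methoxyphenyl pivalate | COc1cc([C@@H](O)CC(=C)C[Si](C)(C)C)ccc1OC(=O)C(C)(C)C | intermediate
7 | O-benzyl-L-tyrosine | N[C@@H](Cc1ccc(OCc2ccccc2)cc1)C(=O)O | starting material
8 | (S)-diazonium carboxylate from 7 (not isolated) | N#[N+][C@@H](Cc1ccc(OCc2ccccc2)cc1)C(=O)[O-] | intermediate
9 | (R)-3-[4-(benzyloxy)benzyl]oxiran-2-one, the α-lactone (not isolated) | O=C1O[C@@H]1Cc1ccc(OCc2ccccc2)cc1 | intermediate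
10 | (S)-3-[4-(benzyloxy)phenyl]-2-hydroxypropanoic acid | O[C@@H](Cc1ccc(OCc2ccccc2)cc1)C(=O)O | intermediate
11 | methyl (S)-3-[4-(benzyloxy)phenyl]-2-hydroxypropanoate | COC(=O)[C@@H](O)Cc1ccc(OCc2ccccc2)cc1 | intermediate
12 | methyl (S)-2-(benzyloxy)-3-[4-(benzyloxy)phenyl]propanoate | COC(=O)[C@@H](OCc1ccccc1)Cc1ccc(OCc2ccccc2)cc1 | intermediate
13 | diisobutylaluminium hemiacetal of 12 (not isolated; hemiacetal carbon undefined) | COC(O[Al](CC(C)C)CC(C)C)[C@@H](OCc1ccccc1)Cc1ccc(OCc2ccccc2)cc1 | intermediate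
14 | (S)-2-(benzyloxy)-3-[4-(benzyloxy)phenyl]propanal | O=C[C@@H](OCc1ccccc1)Cc1ccc(OCc2ccccc2)cc1 | intermediate
15 | (E)-oxocarbenium triflate from 6 and 14 (not isolated) | COc1cc([C@@H](/[O+]=C/[C@@H](OCc2ccccc2)Cc2ccc(OCc3ccccc3)cc2)CC(=C)C[Si](C)(C)C)ccc1OC(=O)C(C)(C)C.[O-]S(=O)(=O)C(F)(F)F | intermediate
16 | 4-[(2S,6R)-6-{(1S)-1-(benzyloxy)-2-[4-(benzyloxy)phenyl]ethyl}-4-methylenetetrahydro-2H-pyran-2-yl]-2-methoxyphenyl pivalate | COc1cc([C@@H]2CC(=C)C[C@H]([C@@H](OCc3ccccc3)Cc3ccc(OCc4ccccc4)cc3)O2)ccc1OC(=O)C(C)(C)C | intermediate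
17 | 4-hydroxy-4-(hydroxymethyl) diol from 16 (not isolated; C4 undefined) | COc1cc([C@@H]2CC(O)(CO)C[C@H]([C@@H](OCc3ccccc3)Cc3ccc(OCc4ccccc4)cc3)O2)ccc1OC(=O)C(C)(C)C | intermediate
18 | 4-[(2S,6R)-6-{(1S)-1-(benzyloxy)-2-[4-(benzyloxy)phenyl]ethyl}-4-oxotetrahydro-2H-pyran-2-yl]-2-methoxyphenyl pivalate | COc1cc([C@@H]2CC(=O)C[C@H]([C@@H](OCc3ccccc3)Cc3ccc(OCc4ccccc4)cc3)O2)ccc1OC(=O)C(C)(C)C | intermediate
19 | (2S,6R)-2-(4-hydroxy-3-methoxyphenyl)-6-{(1S)-1-(benzyloxy)-2-[4-(benzyloxy)phenyl]ethyl}tetrahydro-4H-pyran-4-one | COc1cc([C@@H]2CC(=O)C[C@H]([C@@H](OCc3ccccc3)Cc3ccc(OCc4ccccc4)cc3)O2)ccc1O | intermediate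
20 | (2S,6R)-2-(4-hydroxy-3-methoxyphenyl)-6-[(1S)-1-hydroxy-2-(4-hydroxyphenyl)ethyl]tetrahydro-4H-pyran-4-one | COc1cc([C@@H]2CC(=O)C[C@H]([C@@H](O)Cc3ccc(O)cc3)O2)ccc1O | target

**Step count**

Total: 11 steps. Longest linear sequence: 8 steps (steps 4, 5, 6, 7, 8, 9, 10, 11, from O-benzyl-L-tyrosine).

**Steps most likely to fail**

1. Step 8 (pyran annulation). What may go wrong: ionisation of the benzylic C2–O1 bond with 2-oxonia-Cope scrambling and loss of configurational purity at C2; protodesilylation of the allylsilane before condensation; enolisation of the aldehyde with erosion at C7. Fallback: the ring is closed by oxa-Michael addition instead; the fallback sets out from 2 and 14 and comes back to the route at 18. Wittig reaction of 2 with Ph3P=CHC(O)CH3 should give the enone 2-methoxy-4-[(1E)-3-oxobut-1-en-1-yl]phenyl pivalate F1. Me3SiOTf/Et3N converts it into the silyloxydiene 2-methoxy-4-[(1E)-3-(trimethylsilyloxy)buta-1,3-dien-1-yl]phenyl pivalate F2. BF3·OEt2-mediated Mukaiyama aldol addition of F2 to 14 (Felkin–Anh, 1,2-anti) should give the β-hydroxy enone 4-[(1E,5R,6S)-6-(benzyloxy)-7-[4-(benzyloxy)phenyl]-5-hydroxy-3-oxohept-1-en-1-yl]-2-methoxyphenyl pivalate F3. Acid-catalysed (Amberlyst-15, CH2Cl2) 6-endo oxa-Michael cyclisation, equilibrated to the diequatorial isomer, then gives cis ketone 18. Here C6 is set from C7 and C2 thermodynamically from C6.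

2. Step 3 (asymmetric allylation). What may go wrong: poor enantiofacial selectivity or slow turnover of the BINOL–titanium catalyst with the hindered bifunctional stannane, and protodesilylation during the long reaction time. Fallback: C2 is set by ketone reduction instead; the fallback sets out from 2 and 4 and comes back at 6. BF3·OEt2-promoted addition of 4 to 2 (−78 °C, stannane terminus only) gives the racemic alcohol 4-[1-hydroxy-3-[(trimethylsilyl)methyl]but-3-en-1-yl]-2-methoxyphenyl pivalate F4. Dess–Martin oxidation (NaHCO3 buffer) gives the aryl ketone 2-methoxy-4-{3-[(trimethylsilyl)methyl]but-3-enoyl}phenyl pivalate F5. Corey–Bakshi–Shibata reduction with the (R)-methyl oxazaborolidine and catecholborane (which does not hydroborate the alkene) at −78 °C should give (S)-6.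

3. Step 11 (hydrogenolysis). What may go wrong: over-reduction, that is hydrogenolysis of the benzylic ring bond C2–O1, which the free para hydroxyl activates, competing with the slower cleavage of the secondary alkyl benzyl ether. Fallback: reductive conditions are avoided and the order of deprotection is changed; the fallback sets out from 18 and comes back at 20. BCl3 with pentamethylbenzene as cation scavenger (CH2Cl2, −78 °C) cleaves both benzyl ethers while the pivalate keeps the C2 aryl group electron-poor. This gives the pivalate 4-[(2S,6R)-6-[(1S)-1-hydroxy-2-(4-hydroxyphenyl)ethyl]-4-oxotetrahydro-2H-pyran-2-yl]-2-methoxyphenyl pivalate F6. Methanolysis of F6 (K2CO3, MeOH) then gives 20.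

**Further compounds**

F1 | step 8 | 2-methoxy-4-[(1E)-3-oxobut-1-en-1-yl]phenyl pivalate | COc1cc(/C=C/C(C)=O)ccc1OC(=O)C(C)(C)C
F2 | step 8 | 2-methoxy-4-[(1E)-3-(trimethylsilyloxy)buta-1,3-dien-1-yl]phenyl pivalate | COc1cc(/C=C/C(=C)O[Si](C)(C)C)ccc1OC(=O)C(C)(C)C
F3 | step 8 | 4-[(1E,5R,6S)-6-(benzyloxy)-7-[4-(benzyloxy)phenyl]-5-hydroxy-3-oxohept-1-en-1-yl]-2-methoxyphenyl pivalate | COc1cc(/C=C/C(=O)C[C@@H](O)[C@@H](OCc2ccccc2)Cc2ccc(OCc3ccccc3)cc2)ccc1OC(=O)C(C)(C)C
F4 | step 3 | racemic 4-[1-hydroxy-3-[(trimethylsilyl)methyl]but-3-en-1-yl]-2-methoxyphenyl pivalate | COc1cc(C(O)CC(=C)C[Si](C)(C)C)ccc1OC(=O)C(C)(C)C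
F5 | step 3 | 2-methoxy-4-{3-[(trimethylsilyl)methyl]but-3-enoyl}phenyl pivalate | COc1cc(C(=O)CC(=C)C[Si](C)(C)C)ccc1OC(=O)C(C)(C)C
F6 | step 11 | 4-[(2S,6R)-6-[(1S)-1-hydroxy-2-(4-hydroxyphenyl)ethyl]-4-oxotetrahydro-2H-pyran-2-yl]-2-methoxyphenyl pivalate | COc1cc([C@@H]2CC(=O)C[C@H]([C@@H](O)Cc3ccc(O)cc3)O2)ccc1OC(=O)C(C)(C)C
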